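## Retrosynthetic overview

1. Rings: A cyclohexene, B cyclopentane, C β-lactone, D trimethylcyclohexane. The target is opened to the monocyclic aldehyde acid 20: one aldol-lactonization forms the bond shared by rings B and C (lactone α-carbon to O–CH carbon) and then the lactone C–O bond.
2. Enabling feature: in the cis-fused 6-oxabicyclo[3.2.0]heptan-7-one (rings B/C) the fusion bond carries the lactone C=O on one carbon and the ring oxygen on the other, a β-hydroxy-acid (aldol) retron. Its two carbons hang on the ring-A alkene carbon (through one CH2) and on the neighbouring allylic CH, so a propanoic acid arm and a formyl group on adjacent ring-A atoms close both rings.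
3. 20 comes from tetrasubstituted cyclohexene 16, made by Negishi coupling of enol triflate 15 with a zinc homoenolate; 15 comes from 2-substituted cyclohexenone 13 by reductive enolate triflation.
4. Ring A: enone 11 from β-keto ester 6 and enal 9 by organocatalytic Michael addition/aldol condensation (sets the CH–CH2O centre); the neighbouring centre by trans-selective α′-alkylation.
5. Quaternary centre of ring D: Johnson–Claisen chirality transfer from (R)-isophorol (CBS reduction of isophorone). Ring order: D (bought), then A, then B and C together.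

Key step: step 15

Assumption: the senses of the two catalyst-controlled steps (1 and 7) are assigned from the accepted transition-state models; if either ran the other way, the mirror-image catalyst would be used.

## Route

Step 1
Reactants: 1 isophorone (3,5,5-trimethylcyclohex-2-en-1-one)
Product: 2 (R)-isophorol, (1R)-3,5,5-trimethylcyclohex-2-en-1-ol
Conditions: (S)-2-methyl-CBS-oxazaborolidine (10 mol%), BH3·SMe2, THF, −20 °C; MeOH, then aqueous work-up
Reagents that add atoms: none
Why: CBS reduction of a cyclic enone in which the alkenyl carbon acts as the large group, so the (S)-oxazaborolidine–borane complex should deliver hydride to the face that gives the (R)-allylic alcohol, the centre that later controls the quaternary carbon.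

Step 2
Reactants: 2 (R)-isophorol
Product: 4 ethyl 2-[(1R)-1,5,5-trimethylcyclohex-2-en-1-yl]acetate, via mixed ketene acetal 3 (not isolated)
Conditions: MeC(OEt)3, EtCO2H (5 mol%), xylene, 140 °C, EtOH distilled off
Reagents that add atoms: triethyl orthoacetate, CC(OCC)(OCC)OCC
Why: Johnson–Claisen rearrangement, in which the ketene acetal rearranges suprafacially across the cyclohexenyl allyl unit, so the new C–C bond forms at the methyl-bearing alkene carbon on the face that carried the C–O bond and the carbinol chirality is transferred to the (R)-quaternary centre.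

Step 3
Reactants: 4 ethyl 2-[(1R)-1,5,5-trimethylcyclohex-2-en-1-yl]acetate
Product: 5 ethyl 2-[(1R)-1,3,3-trimethylcyclohexyl]acetate
Conditions: H2 (1 atm), Pd/C, EtOAc, 23 °C
Reagents that add atoms: none
Why: Heterogeneous hydrogenation of the isolated disubstituted ring alkene, which creates and touches no stereocentre.

Step 4
Reactants: 5 ethyl 2-[(1R)-1,3,3-trimethylcyclohexyl]acetate
Product: 6 tert-butyl 3-oxo-4-[(1R)-1,3,3-trimethylcyclohexyl]butanoate
Conditions: t-BuOAc, LiN(SiMe3)2 (3 equiv each), THF, −78 → 0 °C; aqueous HCl work-up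
Reagents that add atoms: tert-butyl acetate, CC(=O)OC(C)(C)C
Why: Crossed Claisen condensation of the lithium enolate of tert-butyl acetate with the ethyl ester, driven by deprotonation of the β-keto ester that forms.

Step 5
Reactants: 7 allyl alcohol (prop-2-en-1-ol)
Product: 8 tert-butyl(diphenyl)(prop-2-en-1-yloxy)silane
Conditions: TBDPSCl, imidazole, CH2Cl2, 0 → 23 °C
Reagents that add atoms: tert-butyl(chloro)diphenylsilane, CC(C)(C)[Si](Cl)(c1ccccc1)c1ccccc1
Why: Standard silylation of a primary alcohol, with the acid-robust tert-butyldiphenylsilyl group chosen to survive the acidic annulation of step 7.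

Step 6
Reactants: 8 tert-butyl(diphenyl)(prop-2-en-1-yloxy)silane
Product: 9 (2E)-4-{[tert-butyl(diphenyl)silyl]oxy}but-2-enal
Conditions: (E)-crotonaldehyde (3 equiv), second-generation Grubbs catalyst RuCl2(=CHPh)(PCy3)(H2IMes) (3 mol%), CH2Cl2, 40 °C
Reagents that add atoms: (E)-crotonaldehyde, C/C=C/C=O
Why: Olefin cross-metathesis of a terminal allyl ether with an electron-poor enal partner, which should give the E-enal selectively with loss of propene.

Step 7
Reactants: 6 tert-butyl 3-oxo-4-[(1R)-1,3,3-trimethylcyclohexyl]butanoate; 9 (2E)-4-{[tert-butyl(diphenyl)silyl]oxy}but-2-enal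
Product: 11 (5R)-5-({[tert-butyl(diphenyl)silyl]oxy}methyl)-2-[(1R)-1,3,3-trimethylcyclohexyl]cyclohex-2-en-1-one, via Michael adduct 10 (not isolated)
Conditions: (S)-2-[diphenyl(trimethylsilyloxy)methyl]pyrrolidine (10 mol%), toluene, 23 °C; then TsOH·H2O (20 mol%), 80 °C
Reagents that add atoms: none
Why: Iminium-catalysed Michael addition of the β-keto ester to the enal, then acid-mediated loss of the tert-butyl ester, decarboxylation and intramolecular aldol condensation (organocatalytic Robinson-type annulation, known for 4-substituted acetoacetates); the nucleophile adds to the face of the E-iminium ion opposite the diphenyl(silyloxy)methyl group of the (S)-catalyst, which should set the (R)-centre bearing the CH2O group, and only the CH2 next to the quaternary ring carbon can close a six-membered ring.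

Step 8
Reactants: 11 (5R)-5-({[tert-butyl(diphenyl)silyl]oxy}methyl)-2-[(1R)-1,3,3-trimethylcyclohexyl]cyclohex-2-en-1-one
Product: 13 (5R,6R)-6-[(benzyloxy)methyl]-5-({[tert-butyl(diphenyl)silyl]oxy}methyl)-2-[(1R)-1,3,3-trimethylcyclohexyl]cyclohex-2-en-1-one, via lithium dienolate 12 (not isolated)
Conditions: LiN(i-Pr)2 (1.05 equiv), THF, −78 °C; BnOCH2Cl, −78 → −40 °C
Reagents that add atoms: benzyl chloromethyl ether, ClCOCc1ccccc1
Why: Kinetic deprotonation at the saturated α′-carbon gives the cross-conjugated enolate, which is alkylated anti to the neighbouring silyloxymethyl group (enolate alkylation of a 5-substituted cyclohexenone, as with carvone), setting the trans relationship of the two CH2O arms.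

Step 9
Reactants: 13 (5R,6R)-6-[(benzyloxy)methyl]-5-({[tert-butyl(diphenyl)silyl]oxy}methyl)-2-[(1R)-1,3,3-trimethylcyclohexyl]cyclohex-2-en-1-one
Product: 15 (5R,6R)-6-[(benzyloxy)methyl]-5-({[tert-butyl(diphenyl)silyl]oxy}methyl)-2-[(1R)-1,3,3-trimethylcyclohexyl]cyclohex-1-en-1-yl trifluoromethanesulfonate, via lithium enolate 14 (not isolated)
Conditions: LiBH(s-Bu)3, THF, −78 °C; then PhNTf2, −78 → 0 °C
Reagents that add atoms: N-phenylbis(trifluoromethanesulfonimide), O=S(=O)(N(c1ccccc1)S(=O)(=O)C(F)(F)F)C(F)(F)F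
Why: Conjugate hydride addition to the β-unsubstituted, α-branched enone generates the enolate regiospecifically on the side of the trimethylcyclohexyl group, and O-triflation fixes it as the tetrasubstituted enol triflate (reductive enolate trapping).

Step 10
Reactants: 15 (5R,6R)-6-[(benzyloxy)methyl]-5-({[tert-butyl(diphenyl)silyl]oxy}methyl)-2-[(1R)-1,3,3-trimethylcyclohexyl]cyclohex-1-en-1-yl trifluoromethanesulfonate
Product: 16 benzyl 3-[(5R,6S)-6-[(benzyloxy)methyl]-5-({[tert-butyl(diphenyl)silyl]oxy}methyl)-2-[(1R)-1,3,3-trimethylcyclohexyl]cyclohex-1-en-1-yl]propanoate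
Conditions: BrCH2CH2CO2Bn, Zn dust, LiCl, THF, 40 °C; then 15, Pd(OAc)2 (5 mol%), SPhos (10 mol%), THF/NMP, 50 °C
Reagents that add atoms: benzyl 3-bromopropanoate (used as its zinc reagent), BrCCC(=O)OCc1ccccc1
Why: Negishi coupling of the enol triflate with a zinc homoenolate installs the propanoate arm without moving the double bond, completing the tetrasubstituted ring-A alkene.

Step 11
Reactants: 16 benzyl 3-[(5R,6S)-6-[(benzyloxy)methyl]-5-({[tert-butyl(diphenyl)silyl]oxy}methyl)-2-[(1R)-1,3,3-trimethylcyclohexyl]cyclohex-1-en-1-yl]propanoate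
Product: 17 benzyl 3-[(5R,6S)-6-[(benzyloxy)methyl]-5-(hydroxymethyl)-2-[(1R)-1,3,3-trimethylcyclohexyl]cyclohex-1-en-1-yl]propanoate
Conditions: HF·pyridine, THF–pyridine, 0 → 23 °C
Reagents that add atoms: none
Why: Fluoride cleavage of the silyl ether, to which the benzyl ether and benzyl ester are inert.

Step 12
Reactants: 17 benzyl 3-[(5R,6S)-6-[(benzyloxy)methyl]-5-(hydroxymethyl)-2-[(1R)-1,3,3-trimethylcyclohexyl]cyclohex-1-en-1-yl]propanoate
Product: 18 benzyl 3-[(5R,6S)-6-[(benzyloxy)methyl]-5-[(butanoyloxy)methyl]-2-[(1R)-1,3,3-trimethylcyclohexyl]cyclohex-1-en-1-yl]propanoate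
Conditions: (n-PrCO)2O, Et3N, DMAP (cat.), CH2Cl2, 0 °C
Reagents that add atoms: butanoic anhydride, CCCC(=O)OC(=O)CCC
Why: DMAP-catalysed acylation of the primary alcohol.

Step 13
Reactants: 18 benzyl 3-[(5R,6S)-6-[(benzyloxy)methyl]-5-[(butanoyloxy)methyl]-2-[(1R)-1,3,3-trimethylcyclohexyl]cyclohex-1-en-1-yl]propanoate
Product: 19 3-[(5R,6S)-5-[(butanoyloxy)methyl]-6-(hydroxymethyl)-2-[(1R)-1,3,3-trimethylcyclohexyl]cyclohex-1-en-1-yl]propanoic acid
Conditions: H2 (1 atm), Pd/C, EtOAc, 23 °C
Reagents that add atoms: none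
Why: Hydrogenolysis removes the benzyl ether and the benzyl ester in one operation, while the hindered tetrasubstituted alkene and the butanoate should not react.

Step 14
Reactants: 19 3-[(5R,6S)-5-[(butanoyloxy)methyl]-6-(hydroxymethyl)-2-[(1R)-1,3,3-trimethylcyclohexyl]cyclohex-1-en-1-yl]propanoic acid
Product: 20 3-[(5R,6S)-5-[(butanoyloxy)methyl]-6-formyl-2-[(1R)-1,3,3-trimethylcyclohexyl]cyclohex-1-en-1-yl]propanoic acid (used crude)
Conditions: Dess–Martin periodinane, CH2Cl2, 0 → 23 °C
Reagents that add atoms: none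
Why: Dess–Martin oxidation of the primary alcohol to the aldehyde in the presence of the free acid under non-basic conditions, so the allylic α-stereocentre should not epimerise.

Step 15
Reactants: 20 3-[(5R,6S)-5-[(butanoyloxy)methyl]-6-formyl-2-[(1R)-1,3,3-trimethylcyclohexyl]cyclohex-1-en-1-yl]propanoic acid
Product: 22 target, the butanoate of the tricyclic β-lactone (ring A cyclohexene fused to cyclopentane ring B, which is cis-fused to the oxetan-2-one), via ammonium enolate 21 (not isolated)
Conditions: 2-bromo-1-propylpyridinium triflate (3 equiv), 4-pyrrolidinopyridine (1.5 equiv), i-Pr2NEt (4 equiv), CH2Cl2, 23 °C, slow addition of 20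
Reagents that add atoms: none
Why: Nucleophile-catalysed aldol-lactonization: the acid is activated by the 2-bromopyridinium salt and passed to 4-pyrrolidinopyridine, i-Pr2NEt turns the acylammonium ion into ammonium enolate 21, its α-carbon adds to the aldehyde carbon to forge the bond between the lactone α-carbon and the O–CH carbon, and the aldolate oxygen then attacks the acylammonium carbonyl and releases the catalyst. The closest known reaction type is the aldol-lactonization of aldehyde acids to cyclopentane-fused β-lactones under these conditions. Ring B closes in a 5-exo-trig (enolexo) aldol and the β-lactone in a 4-exo-trig acyl substitution; only the syn-aldolate can lactonize, so the cis fusion of the two new CH centres is enforced. Their absolute sense is controlled by the aldehyde-bearing ring stereocentre: the carbonyl oxygen and the acylammonium arm should take the face of the forming cyclopentane that carries the ring-fusion hydrogen, anti to the neighbouring CH(CH2O2CPr) ring carbon, giving (S) at the lactone α-carbon and (R) at the O–CH carbon. The step needs enolization of the activated acid only, in the presence of the α-branched allylic aldehyde and the butanoate; this is secured because only the acylammonium α-protons are acidified, the aldehyde has a single hindered α-hydrogen, and slow addition keeps its concentration low so that epimerisation and intermolecular aldol reaction should not compete.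

## Compound list

1 | isophorone (3,5,5-trimethylcyclohex-2-en-1-one) | CC1=CC(=O)CC(C)(C)C1 | starting material
2 | (1R)-3,5,5-trimethylcyclohex-2-en-1-ol | O[C@H]1C=C(C)CC(C)(C)C1 | intermediate
3 | 1-ethoxy-1-{[(1R)-3,5,5-trimethylcyclohex-2-en-1-yl]oxy}ethene (mixed ketene acetal) | C=C(OCC)O[C@H]1C=C(C)CC(C)(C)C1 | intermediate
4 | ethyl 2-[(1R)-1,5,5-trimethylcyclohex-2-en-1-yl]acetate | CCOC(=O)C[C@]1(C)C=CCC(C)(C)C1 | intermediate
5 | ethyl 2-[(1R)-1,3,3-trimethylcyclohexyl]acetate | CCOC(=O)C[C@]1(C)CCCC(C)(C)C1 | intermediate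
6 | tert-butyl 3-oxo-4-[(1R)-1,3,3-trimethylcyclohexyl]butanoate | CC(C)(C)OC(=O)CC(=O)C[C@]1(C)CCCC(C)(C)C1 | intermediate
7 | allyl alcohol (prop-2-en-1-ol) | OCC=C | starting material
8 | tert-butyl(diphenyl)(prop-2-en-1-yloxy)silane | C=CCO[Si](c1ccccc1)(c1ccccc1)C(C)(C)C | intermediate
9 | (2E)-4-{[tert-butyl(diphenyl)silyl]oxy}but-2-enal | O=C/C=C/CO[Si](c1ccccc1)(c1ccccc1)C(C)(C)C | intermediate
10 | tert-butyl 2-[(2R)-1-{[tert-butyl(diphenyl)silyl]oxy}-4-oxobutan-2-yl]-3-oxo-4-[(1R)-1,3,3-trimethylcyclohexyl]butanoate (Michael adduct, both epimers at C2 of the butanoate) | CC(C)(C)OC(=O)C([C@@H](CC=O)CO[Si](c1ccccc1)(c1ccccc1)C(C)(C)C)C(=O)C[C@]1(C)CCCC(C)(C)C1 | intermediate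
11 | (5R)-5-({[tert-butyl(diphenyl)silyl]oxy}methyl)-2-[(1R)-1,3,3-trimethylcyclohexyl]cyclohex-2-en-1-one | CC(C)(C)[Si](OC[C@@H]1CC=C([C@]2(C)CCCC(C)(C)C2)C(=O)C1)(c1ccccc1)c1ccccc1 | intermediate
12 | lithium (3R)-3-({[tert-butyl(diphenyl)silyl]oxy}methyl)-6-[(1R)-1,3,3-trimethylcyclohexyl]cyclohexa-1,5-dien-1-olate | CC(C)(C)[Si](OC[C@@H]1CC=C([C@]2(C)CCCC(C)(C)C2)C([O-])=C1)(c1ccccc1)c1ccccc1.[Li+] | intermediate
13 | (5R,6R)-6-[(benzyloxy)methyl]-5-({[tert-butyl(diphenyl)silyl]oxy}methyl)-2-[(1R)-1,3,3-trimethylcyclohexyl]cyclohex-2-en-1-one | CC(C)(C)[Si](OC[C@@H]1CC=C([C@]2(C)CCCC(C)(C)C2)C(=O)[C@H]1COCc1ccccc1)(c1ccccc1)c1ccccc1 | intermediate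
14 | lithium (5R,6R)-6-[(benzyloxy)methyl]-5-({[tert-butyl(diphenyl)silyl]oxy}methyl)-2-[(1R)-1,3,3-trimethylcyclohexyl]cyclohex-1-en-1-olate | CC(C)(C)[Si](OC[C@@H]1CCC([C@]2(C)CCCC(C)(C)C2)=C([O-])[C@H]1COCc1ccccc1)(c1ccccc1)c1ccccc1.[Li+] | intermediate
15 | (5R,6R)-6-[(benzyloxy)methyl]-5-({[tert-butyl(diphenyl)silyl]oxy}methyl)-2-[(1R)-1,3,3-trimethylcyclohexyl]cyclohex-1-en-1-yl trifluoromethanesulfonate | CC(C)(C)[Si](OC[C@@H]1CCC([C@]2(C)CCCC(C)(C)C2)=C(OS(=O)(=O)C(F)(F)F)[C@H]1COCc1ccccc1)(c1ccccc1)c1ccccc1 | intermediate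
16 | benzyl 3-[(5R,6S)-6-[(benzyloxy)methyl]-5-({[tert-butyl(diphenyl)silyl]oxy}methyl)-2-[(1R)-1,3,3-trimethylcyclohexyl]cyclohex-1-en-1-yl]propanoate | CC(C)(C)[Si](OC[C@@H]1CCC([C@]2(C)CCCC(C)(C)C2)=C(CCC(=O)OCc2ccccc2)[C@H]1COCc1ccccc1)(c1ccccc1)c1ccccc1 | intermediate
17 | benzyl 3-[(5R,6S)-6-[(benzyloxy)methyl]-5-(hydroxymethyl)-2-[(1R)-1,3,3-trimethylcyclohexyl]cyclohex-1-en-1-yl]propanoate | OC[C@@H]1CCC([C@]2(C)CCCC(C)(C)C2)=C(CCC(=O)OCc2ccccc2)[C@H]1COCc1ccccc1 | intermediate
18 | benzyl 3-[(5R,6S)-6-[(benzyloxy)methyl]-5-[(butanoyloxy)methyl]-2-[(1R)-1,3,3-trimethylcyclohexyl]cyclohex-1-en-1-yl]propanoate | CCCC(=O)OC[C@@H]1CCC([C@]2(C)CCCC(C)(C)C2)=C(CCC(=O)OCc2ccccc2)[C@H]1COCc1ccccc1 | intermediate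
19 | 3-[(5R,6S)-5-[(butanoyloxy)methyl]-6-(hydroxymethyl)-2-[(1R)-1,3,3-trimethylcyclohexyl]cyclohex-1-en-1-yl]propanoic acid | CCCC(=O)OC[C@@H]1CCC([C@]2(C)CCCC(C)(C)C2)=C(CCC(=O)O)[C@H]1CO | intermediate
20 | 3-[(5R,6S)-5-[(butanoyloxy)methyl]-6-formyl-2-[(1R)-1,3,3-trimethylcyclohexyl]cyclohex-1-en-1-yl]propanoic acid | CCCC(=O)OC[C@@H]1CCC([C@]2(C)CCCC(C)(C)C2)=C(CCC(=O)O)[C@H]1C=O | intermediate
21 | ammonium enolate of 20 (enolate of its 1-acyl-4-(pyrrolidin-1-yl)pyridinium ion) | CCCC(=O)OC[C@@H]1CCC([C@]2(C)CCCC(C)(C)C2)=C(CC=C([O-])[n+]2ccc(cc2)N2CCCC2)[C@H]1C=O | intermediate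
22 | CNP0144861.2: butanoate of the tricyclic β-lactone; (R) at CH–CH2O2CPr, (S) at the ring-A/B fusion CH, (R) at O–CH, (S) at the lactone α-CH, (R) at the quaternary carbon | CCCC(=O)OC[C@@H]1CCC([C@]2(C)CCCC(C)(C)C2)=C2C[C@@H]3C(=O)O[C@@H]3[C@H]21 | target

## Step count and risks

Total: 15 steps. Longest linear sequence: 13 steps (1–4 and 7–15, isophorone to 22); the enal branch (steps 5–6) adds two.

**Step 10.** Oxidative addition or transmetalation may stall at the triflate carbon, which is flanked by the tert-alkyl-bearing alkene carbon and a branched ring carbon, so that the triflate is reduced or hydrolysed back to the ketone instead of coupling. The fallback sets out from 13 and comes back at 16; it brings in the propanoate arm by carbonyl addition and allylic transposition instead of cross-coupling. Enone 13 takes up allylmagnesium bromide at the carbonyl carbon to give the tertiary allylic alcohol F1. Ionisation with BF3·OEt2 in the presence of Et3SiH should deliver hydride to the unsubstituted end of the allyl cation and move the double bond into the tetrasubstituted position, giving the allyl-substituted cyclohexene F2. Hydroboration of the terminal alkene with 9-BBN and oxidative work-up gives the primary alcohol F3, oxidation (TEMPO, PhI(OAc)2, aqueous MeCN) gives the acid F4, and benzylation (BnBr, K2CO3, DMF) gives 16.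

**Step 15.** The allylic, α-branched aldehyde may epimerise, the aldol event may show low facial selectivity, or the activated acid may oligomerise. The fallback sets out from 20 and comes back at 22; it uses a metal-templated thioester aldol followed by a separate lactonisation. Acid 20 is converted into the S-phenyl thioester F5 (PhSH, DCC, DMAP). Soft enolisation with MgBr2·OEt2 and i-Pr2NEt should give, through a chelate that ties the thioester enolate to the aldehyde oxygen, the cis-β-hydroxy thioester F6 with the same substrate-controlled facial sense. Thiophilic activation with AgO2CCF3 then closes the β-lactone to 22 with loss of benzenethiolate.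

**Step 2.** Acid-promoted ionisation of the hindered allylic ketene acetal (elimination to dienes, erosion of enantiopurity) may outrun a rearrangement that must build a C–C bond syn-axial to a ring methyl group. The fallback sets out from 2 and comes back at 6; it is an Ireland–Claisen route that avoids acid and high temperature and reaches the β-keto ester by a different homologation. Alcohol 2 is acetylated (Ac2O, pyridine, DMAP) to the acetate F7. LiN(i-Pr)2 and Me3SiCl give the silyl ketene acetal, which should rearrange on warming to 60 °C, with the same suprafacial chirality transfer, to the acid F8. Hydrogenation (H2, Pd/C) gives the saturated acid F9, and activation with carbonyldiimidazole followed by Mg(O2CCH2CO2t-Bu)2 gives 6 after decarboxylation.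

Further compounds

F1 | step 10 | (5R,6R)-6-[(benzyloxy)methyl]-5-({[tert-butyl(diphenyl)silyl]oxy}methyl)-1-(prop-2-en-1-yl)-2-[(1R)-1,3,3-trimethylcyclohexyl]cyclohex-2-en-1-ol (both C1 epimers) | CC(C)(C)[Si](OC[C@@H]1CC=C([C@]2(C)CCCC(C)(C)C2)C(O)(CC=C)[C@H]1COCc1ccccc1)(c1ccccc1)c1ccccc1
F2 | step 10 | tert-butyl({(1R,2S)-2-[(benzyloxy)methyl]-3-(prop-2-en-1-yl)-4-[(1R)-1,3,3-trimethylcyclohexyl]cyclohex-3-en-1-yl}methoxy)diphenylsilane | CC(C)(C)[Si](OC[C@@H]1CCC([C@]2(C)CCCC(C)(C)C2)=C(CC=C)[C@H]1COCc1ccccc1)(c1ccccc1)c1ccccc1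
F3 | step 10 | 3-[(5R,6S)-6-[(benzyloxy)methyl]-5-({[tert-butyl(diphenyl)silyl]oxy}methyl)-2-[(1R)-1,3,3-trimethylcyclohexyl]cyclohex-1-en-1-yl]propan-1-ol | CC(C)(C)[Si](OC[C@@H]1CCC([C@]2(C)CCCC(C)(C)C2)=C(CCCO)[C@H]1COCc1ccccc1)(c1ccccc1)c1ccccc1
F4 | step 10 | 3-[(5R,6S)-6-[(benzyloxy)methyl]-5-({[tert-butyl(diphenyl)silyl]oxy}methyl)-2-[(1R)-1,3,3-trimethylcyclohexyl]cyclohex-1-en-1-yl]propanoic acid | CC(C)(C)[Si](OC[C@@H]1CCC([C@]2(C)CCCC(C)(C)C2)=C(CCC(=O)O)[C@H]1COCc1ccccc1)(c1ccccc1)c1ccccc1
F5 | step 15 | S-phenyl 3-[(5R,6S)-5-[(butanoyloxy)methyl]-6-formyl-2-[(1R)-1,3,3-trimethylcyclohexyl]cyclohex-1-en-1-yl]propanethioate | CCCC(=O)OC[C@@H]1CCC([C@]2(C)CCCC(C)(C)C2)=C(CCC(=O)Sc2ccccc2)[C@H]1C=O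
F6 | step 15 | S-phenyl (2S,3R,3aS,4R)-4-[(butanoyloxy)methyl]-3-hydroxy-7-[(1R)-1,3,3-trimethylcyclohexyl]-2,3,3a,4,5,6-hexahydro-1H-indene-2-carbothioate | CCCC(=O)OC[C@@H]1CCC([C@]2(C)CCCC(C)(C)C2)=C2C[C@H](C(=O)Sc3ccccc3)[C@H](O)[C@H]21
F7 | step 2 | (1R)-3,5,5-trimethylcyclohex-2-en-1-yl acetate | CC(=O)O[C@H]1C=C(C)CC(C)(C)C1
F8 | step 2 | 2-[(1R)-1,5,5-trimethylcyclohex-2-en-1-yl]acetic acid | OC(=O)C[C@]1(C)C=CCC(C)(C)C1
F9 | step 2 | 2-[(1R)-1,3,3-trimethylcyclohexyl]acetic acid | OC(=O)C[C@]1(C)CCCC(C)(C)C1
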